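**Retrosynthetic overview**

1. The strategy rests on the trisubstituted C13=C14 alkene, in which C12 and the C15 carboxyl are cis (13Z). This geometry equals syn addition of a C12 organocopper and CO2 across propyne, forming C12–C13 and C14–C15 in one flask.
2. The C12 Grignard reagent comes from a primary bromide. C12 is freed from an isopropyl ketone by α-hydroxylation and Pb(OAc)4 cleavage (C12–C13 cut).
3. The 6α-hydroxy-8(17)-ene array comes from a ring-C-seco enal: γ-hydroxylation at C6 through the dienyl acetate, then reductive 1,3-transposition of the enal tosylhydrazone.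
4. No ring is formed. Rings A and B, with C4, C5, C9 and C10, are taken unchanged from abietic acid; ring C is opened at its C13=C14 bond by ozonolysis.
5. Endgame: removal of both silyl ethers and selective benzoylation of the primary C18 hydroxyl.

Key step: step 13

Remark: the target is read as 18-benzoyloxy-6α-hydroxylabda-8(17),13Z-dien-15-oic acid of the normal labdane series; labdane numbering is used for every intermediate, so the aldehyde carbon released from ring C of abietic acid (abietane C14) is called C17 and the ketone carbon is C13.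

**Route**

Step 1
Reactants: 1 abietic acid
Product: 2 abietinol (abieta-7,13-dien-18-ol)
Conditions: LiAlH4, THF, 0 → 65 °C; aqueous NaOH work-up
Reagents that add atoms: none
Why: Hydride reduction of the neopentyl C18 carboxylic acid by LiAlH4 should give the primary alcohol while the 7,13-diene and the four stereocentres C4, C5, C9 and C10 stay untouched.

Step 2
Reactants: 2 abietinol
Product: 3 abietinol 18-O-tert-butyldimethylsilyl ether
Conditions: TBSCl, imidazole, DMF, 23 °C
Reagents that add atoms: tert-butyldimethylsilyl chloride, CC(C)(C)[Si](C)(C)Cl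
Why: Silyl ether formation at the primary neopentyl hydroxyl gives a group that should survive ozone, peracid, amide base and the magnesium and copper reagents used later.

Step 3
Reactants: 3 abietinol 18-O-tert-butyldimethylsilyl ether
Product: 4 ring-C-seco keto-enal (C7=C8, C17 formyl on C8, 4-methyl-3-oxopentyl chain on C9β, 18-OTBS)
Conditions: O3 (1.0 equiv, Sudan Red 7B end point), CH2Cl2–MeOH, −78 °C; Me2S, −78 → 23 °C
Reagents that add atoms: ozone, [O-][O+]=O
Why: Ozonolysis with reductive work-up should cleave the more electron-rich and less hindered ring C alkene (abietane C13=C14) first, and the surviving C7=C8 bond then belongs to an electron-poor enal that reacts far more slowly with ozone, so one equivalent stops at the keto-enal.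

Step 4
Reactants: 4 ring-C-seco keto-enal
Product: 5 dienyl acetate (C17 acetoxymethylidene on C8 and C6=C7; E/Z mixture at C8=C17)
Conditions: Ac2O, Et3N, DMAP (cat.), CH2Cl2, 23 → 40 °C
Reagents that add atoms: acetic anhydride, CC(=O)OC(C)=O
Why: Dienol acetate formation should occur only at the enal, which is O-acylated and deprotonated at its single γ position C6, whereas the saturated isopropyl ketone is not enolised by an amine base.

Step 5
Reactants: 5 dienyl acetate
Product: 6 6α-hydroxy keto-enal (C7=C8, C17 formyl, 6α-OH, 18-OTBS)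
Conditions: mCPBA (1.05 equiv), NaHCO3, CH2Cl2–H2O, 0 °C
Reagents that add atoms: 3-chloroperbenzoic acid, O=C(OO)c1cccc(Cl)c1
Why: Peracid γ-hydroxylation of a dienol acetate (a vinylogous Rubottom-type oxidation) should epoxidise the distal C6=C7 bond from the α face, because the β face at C6 lies under the axial methyl groups on C4 and C10, and the epoxide opens at C7 with loss of the acetyl group to return the enal carrying the new equatorial 6α-hydroxyl.

Step 6
Reactants: 6 6α-hydroxy keto-enal
Product: 7 6α,18-bis(TBS-oxy) keto-enal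
Conditions: TBSOTf, 2,6-lutidine, CH2Cl2, −78 → 0 °C
Reagents that add atoms: tert-butyldimethylsilyl triflate, CC(C)(C)[Si](C)(C)OS(=O)(=O)C(F)(F)F
Why: Silyl ether formation with the triflate and a hindered pyridine base should cap the hindered allylic 6α-hydroxyl at low temperature without enolising the aldehyde or the ketone.

Step 7
Reactants: 7 6α,18-bis(TBS-oxy) keto-enal
Product: 9 6α,18-bis(TBS-oxy) 8(17)-methylene isopropyl ketone, via C17 tosylhydrazone 8 (not isolated)
Conditions: TsNHNH2 (1.05 equiv), THF, 23 °C; solvent change to CHCl3, catecholborane, 0 °C; NaOAc·3H2O, 60 °C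
Reagents that add atoms: none
Why: Reductive 1,3-transposition of an α,β-unsaturated tosylhydrazone: the conjugated aldehyde should condense with one equivalent of tosylhydrazide much faster than the hindered ketone, catecholborane reduces the C=N bond, and the allylic diazene formed on loss of sulfinate expels N2 by a retro-ene hydrogen shift to C7, which moves the alkene to the exocyclic C8=C17 position without touching a stereocentre.

Step 8
Reactants: 9 6α,18-bis(TBS-oxy) 8(17)-methylene isopropyl ketone
Product: 10 12-hydroxy ketone (C12 epimers)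
Conditions: KN(SiMe3)2, THF, −78 °C; 2-(phenylsulfonyl)-3-phenyloxaziridine, −78 °C; aq. NH4Cl
Reagents that add atoms: 2-(phenylsulfonyl)-3-phenyloxaziridine, O=S(=O)(c1ccccc1)N1OC1c1ccccc1
Why: Davis oxaziridine hydroxylation of the kinetic potassium enolate, which should form at the less hindered C12 methylene and not at the isopropyl methine; the C12 configuration is irrelevant because this carbon becomes a carbonyl in the next step.

Step 9
Reactants: 10 12-hydroxy ketone
Product: 11 6α,18-bis(TBS-oxy)-13,14,15,16-tetranorlabd-8(17)-en-12-al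
Conditions: Pb(OAc)4, MeOH–PhH (1:1), 0 °C
Reagents that add atoms: none
Why: Criegee-type ketol cleavage by Pb(OAc)4 through the methanol hemiketal should cut the C12–C13 bond to give the C12 aldehyde and methyl 2-methylpropanoate, and the 1,1-disubstituted alkene and silyl ethers are inert at 0 °C.

Step 10
Reactants: 11 6α,18-bis(TBS-oxy)-13,14,15,16-tetranorlabd-8(17)-en-12-al
Product: 12 6α,18-bis(TBS-oxy)-13,14,15,16-tetranorlabd-8(17)-en-12-ol
Conditions: NaBH4, MeOH, 0 °C
Reagents that add atoms: none
Why: Hydride reduction of the aldehyde by NaBH4 should give the primary alcohol without affecting the alkene or the silyl ethers.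

Step 11
Reactants: 12 6α,18-bis(TBS-oxy)-13,14,15,16-tetranorlabd-8(17)-en-12-ol
Product: 13 12-bromo-6α,18-bis(TBS-oxy)-13,14,15,16-tetranorlabd-8(17)-ene
Conditions: CBr4, PPh3, 2,6-lutidine, CH2Cl2, 0 °C
Reagents that add atoms: carbon tetrabromide, BrC(Br)(Br)Br
Why: Appel bromination should convert the unhindered primary alcohol into the bromide by SN2 displacement of the oxyphosphonium group, the lutidine buffer keeping the silyl ethers intact.

Step 12
Reactants: 13 12-bromo-6α,18-bis(TBS-oxy)-13,14,15,16-tetranorlabd-8(17)-ene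
Product: 14 C12 Grignard reagent (alkylmagnesium bromide, ether solution, titrated)
Conditions: Mg turnings (activated with BrCH2CH2Br), Et2O, 35 °C
Reagents that add atoms: magnesium, [Mg]
Why: Grignard formation by magnesium insertion into the primary C–Br bond should tolerate the silyl ethers and the remote 1,1-disubstituted alkene, since a pent-4-enyl-type radical on the metal surface has no fast cyclisation path.

Step 13
Reactants: 14 C12 Grignard reagent; 15 propyne; 16 carbon dioxide
Product: 19 6α,18-bis(TBS-oxy)labda-8(17),13Z-dien-15-oic acid, via C12 alkylcopper–MgBr2 species 17 (not isolated), via (Z)-C14 alkenylcopper 18 (not isolated)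
Conditions: CuBr·SMe2 (1.0 equiv), Et2O–Me2S, −45 °C, 2 h; 15 (3 equiv), −25 °C, 3 h; HMPA (2 equiv), P(OEt)3 (0.1 equiv), 16 (1 atm), −40 → 23 °C; 1 M HCl
Reagents that add atoms: none
Why: Grignard reagent 14 should transmetalate to CuBr·SMe2 at −45 °C to give alkylcopper 17, which adds across propyne in a four-centre syn carbometalation with C12 going to the internal alkyne carbon (C13) and copper to the terminal carbon (C14), so that alkenylcopper 18 has C12 and copper cis. Activation of 18 by HMPA and catalytic P(OEt)3 should let CO2 insert into the C14–Cu bond with retention, forming C14–C15 and hence the 13Z acid. The closest known reaction type is the carbocupration of terminal alkynes by alkylcopper–magnesium halide reagents with electrophilic trapping of the alkenylcopper, here by carboxylation. No ring is closed and no stereocentre is created; the only stereochemical element formed is the C13=C14 geometry, which is fixed by the syn stereospecificity of the addition and the configurational stability of the alkenylcopper at low temperature. The step needs copper on the terminal carbon, which the steric and electronic bias of a terminal alkyne secures, and addition in preference to deprotonation of propyne, which the weakly basic alkylcopper–MgBr2 species in Et2O–Me2S secures. The 8(17)-alkene and both silyl ethers should be inert, since unactivated alkenes do not undergo carbocupration.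

Step 14
Reactants: 19 6α,18-bis(TBS-oxy)labda-8(17),13Z-dien-15-oic acid
Product: 20 6α,18-dihydroxylabda-8(17),13Z-dien-15-oic acid
Conditions: HF·pyridine, pyridine, THF, 0 → 23 °C
Reagents that add atoms: none
Why: Fluoride-mediated cleavage of both silyl ethers under pyridine-buffered conditions should not isomerise the exocyclic alkene or the Z-enoic acid.

Step 15
Reactants: 20 6α,18-dihydroxylabda-8(17),13Z-dien-15-oic acid; 21 benzoyl chloride
Product: 23 18-benzoyloxy-6α-hydroxylabda-8(17),13Z-dien-15-oic acid (CNP0304840.1), via mixed benzoic anhydride 22 (not isolated)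
Conditions: 21 (2.1 equiv), pyridine, CH2Cl2, −20 → 0 °C; then THF–H2O, NaHCO3, 23 °C; acidify to pH 3
Reagents that add atoms: none
Why: Selective esterification: acylation under pyridine catalysis should be much faster at the primary C18 hydroxyl than at the secondary 6α-hydroxyl flanked by C5 and the C4 substituents, and the mixed benzoic anhydride formed at the carboxyl group is hydrolysed back to the acid in the aqueous bicarbonate stage.

**Compound list**

1 | abietic acid (abieta-7,13-dien-18-oic acid) | C12=CC[C@H]3[C@](C)(C(=O)O)CCC[C@]3(C)[C@H]1CCC(C(C)C)=C2 | starting material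
2 | abietinol (abieta-7,13-dien-18-ol) | C12=CC[C@H]3[C@](C)(CO)CCC[C@]3(C)[C@H]1CCC(C(C)C)=C2 | intermediate
3 | abietinol 18-O-tert-butyldimethylsilyl ether | C12=CC[C@H]3[C@](C)(CO[Si](C)(C)C(C)(C)C)CCC[C@]3(C)[C@H]1CCC(C(C)C)=C2 | intermediate
4 | ring-C-seco keto-enal: trans-decalin with C7=C8, formyl (C17) on C8, 4-methyl-3-oxopentyl on C9β, CH2OTBS (C18) on C4α | O=CC1=CC[C@H]2[C@](C)(CO[Si](C)(C)C(C)(C)C)CCC[C@]2(C)[C@H]1CCC(=O)C(C)C | intermediate
5 | dienyl acetate: acetoxymethylidene (C17) on C8, C6=C7, E/Z mixture at C8=C17, otherwise as 4 | CC(=O)OC=C1C=C[C@H]2[C@](C)(CO[Si](C)(C)C(C)(C)C)CCC[C@]2(C)[C@H]1CCC(=O)C(C)C | intermediate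
6 | 6α-hydroxy keto-enal (6α-OH, C7=C8, C17 formyl, 18-OTBS) | O=CC1=C[C@H](O)[C@H]2[C@](C)(CO[Si](C)(C)C(C)(C)C)CCC[C@]2(C)[C@H]1CCC(=O)C(C)C | intermediate
7 | 6α,18-bis(TBS-oxy) keto-enal | O=CC1=C[C@H](O[Si](C)(C)C(C)(C)C)[C@H]2[C@](C)(CO[Si](C)(C)C(C)(C)C)CCC[C@]2(C)[C@H]1CCC(=O)C(C)C | intermediate
8 | C17 tosylhydrazone of 7 (not isolated) | Cc1ccc(cc1)S(=O)(=O)NN=CC1=C[C@H](O[Si](C)(C)C(C)(C)C)[C@H]2[C@](C)(CO[Si](C)(C)C(C)(C)C)CCC[C@]2(C)[C@H]1CCC(=O)C(C)C | intermediate
9 | 6α,18-bis(TBS-oxy) 8(17)-methylene isopropyl ketone (4-methyl-3-oxopentyl on C9β) | C=C1C[C@H](O[Si](C)(C)C(C)(C)C)[C@H]2[C@](C)(CO[Si](C)(C)C(C)(C)C)CCC[C@]2(C)[C@H]1CCC(=O)C(C)C | intermediate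
10 | 12-hydroxy ketone, C12 epimers (2-hydroxy-4-methyl-3-oxopentyl on C9β) | C=C1C[C@H](O[Si](C)(C)C(C)(C)C)[C@H]2[C@](C)(CO[Si](C)(C)C(C)(C)C)CCC[C@]2(C)[C@H]1CC(O)C(=O)C(C)C | intermediate
11 | 6α,18-bis(TBS-oxy)-13,14,15,16-tetranorlabd-8(17)-en-12-al | C=C1C[C@H](O[Si](C)(C)C(C)(C)C)[C@H]2[C@](C)(CO[Si](C)(C)C(C)(C)C)CCC[C@]2(C)[C@H]1CC=O | intermediate
12 | 6α,18-bis(TBS-oxy)-13,14,15,16-tetranorlabd-8(17)-en-12-ol | C=C1C[C@H](O[Si](C)(C)C(C)(C)C)[C@H]2[C@](C)(CO[Si](C)(C)C(C)(C)C)CCC[C@]2(C)[C@H]1CCO | intermediate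
13 | 12-bromo-6α,18-bis(TBS-oxy)-13,14,15,16-tetranorlabd-8(17)-ene | C=C1C[C@H](O[Si](C)(C)C(C)(C)C)[C@H]2[C@](C)(CO[Si](C)(C)C(C)(C)C)CCC[C@]2(C)[C@H]1CCBr | intermediate
14 | C12 Grignard reagent (alkylmagnesium bromide) of 13 | C=C1C[C@H](O[Si](C)(C)C(C)(C)C)[C@H]2[C@](C)(CO[Si](C)(C)C(C)(C)C)CCC[C@]2(C)[C@H]1CC[Mg]Br | intermediate
15 | propyne | CC#C | starting material
16 | carbon dioxide | O=C=O | starting material
17 | C12 alkylcopper, MgBr2 complex (not isolated) | C=C1C[C@H](O[Si](C)(C)C(C)(C)C)[C@H]2[C@](C)(CO[Si](C)(C)C(C)(C)C)CCC[C@]2(C)[C@H]1CC[Cu] | intermediate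
18 | (Z)-C14 alkenylcopper, C12 and Cu cis (not isolated) | C=C1C[C@H](O[Si](C)(C)C(C)(C)C)[C@H]2[C@](C)(CO[Si](C)(C)C(C)(C)C)CCC[C@]2(C)[C@H]1CC/C(C)=C\[Cu] | intermediate
19 | 6α,18-bis(TBS-oxy)labda-8(17),13Z-dien-15-oic acid | C=C1C[C@H](O[Si](C)(C)C(C)(C)C)[C@H]2[C@](C)(CO[Si](C)(C)C(C)(C)C)CCC[C@]2(C)[C@H]1CC/C(C)=C\C(=O)O | intermediate
20 | 6α,18-dihydroxylabda-8(17),13Z-dien-15-oic acid | C=C1C[C@H](O)[C@H]2[C@](C)(CO)CCC[C@]2(C)[C@H]1CC/C(C)=C\C(=O)O | intermediate
21 | benzoyl chloride | O=C(Cl)c1ccccc1 | starting material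
22 | mixed benzoic anhydride of the 18-benzoate (not isolated) | C=C1C[C@H](O)[C@H]2[C@](C)(COC(=O)c3ccccc3)CCC[C@]2(C)[C@H]1CC/C(C)=C\C(=O)OC(=O)c1ccccc1 | intermediate
23 | 18-benzoyloxy-6α-hydroxylabda-8(17),13Z-dien-15-oic acid (CNP0304840.1) | C=C1C[C@H](O)[C@H]2[C@](C)(COC(=O)c3ccccc3)CCC[C@]2(C)[C@H]1CC/C(C)=C\C(=O)O | target

**Step count and risks**

Total step count: 15. Longest linear sequence: 15 steps (1 → 23).

Steps most likely to fail:

Step 13. The alkylcopper may be quenched by the acetylenic hydrogen of propyne, or CO2 insertion into the alkenylcopper may be too slow, so that the alkene is only protonated on work-up. The fallback sets out from bromide 13 and comes back at acid 19. Zinc insertion (Zn dust, LiCl, THF, 50 °C) would give the alkylzinc bromide F1. Negishi coupling (Pd(PPh3)4, THF, 23 → 50 °C) with methyl (Z)-3-iodobut-2-enoate F2 would follow; F2 is made from methyl but-2-ynoate by anti hydroiodination with NaI in AcOH. The coupling should proceed with retention of the iodoalkene geometry to the methyl ester F3. Saponification (LiOH, THF–MeOH–H2O, 23 °C) would then give 19. The Z geometry is here carried in from the iodoenoate.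

Step 5. The peracid may attack the enol acetate double bond instead of C6=C7, or oxidise the product further. The fallback sets out from dienyl acetate 5 and comes back at hydroxy enal 6. Catalytic dihydroxylation (OsO4 cat., N-methylmorpholine N-oxide, acetone–H2O, 0 °C) should take the less hindered, disubstituted C6=C7 bond from the α face and give the 6α,7α-diol enol acetate F4, which can be purified. Methanolysis (K2CO3, MeOH, 0 °C) would then release the 6α,7α-dihydroxy aldehyde F5, which should lose its C7 hydroxyl by E1cB dehydration in the same flask to give 6.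

Step 7. Hydrazone formation or borane reduction may spill over to the C13 ketone, or the diazene may decompose without transposition. The fallback sets out from keto-enal 7 and comes back at ketone 9. Reduction of both carbonyls (NaBH4, CeCl3·7H2O, MeOH, −20 °C) would give the diol F6. Mitsunobu reaction of its primary allylic hydroxyl with 2-nitrobenzenesulfonylhydrazide (PPh3, diethyl azodicarboxylate, THF, −30 °C) should give the N-allyl sulfonylhydrazide F7; the hindered secondary carbinol should not react. On warming to 23 °C, F7 loses sulfinic acid and N2 through the allylic diazene and its retro-ene shift to give the 8(17)-methylene alcohol F8. Dess–Martin periodinane oxidation (CH2Cl2, 23 °C) would return 9.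

**Further compounds**

F1 | step 13 | C12 alkylzinc bromide of 13 | C=C1C[C@H](O[Si](C)(C)C(C)(C)C)[C@H]2[C@](C)(CO[Si](C)(C)C(C)(C)C)CCC[C@]2(C)[C@H]1CC[Zn]Br
F2 | step 13 | methyl (Z)-3-iodobut-2-enoate | C/C(I)=C/C(=O)OC
F3 | step 13 | methyl 6α,18-bis(TBS-oxy)labda-8(17),13Z-dien-15-oate | C=C1C[C@H](O[Si](C)(C)C(C)(C)C)[C@H]2[C@](C)(CO[Si](C)(C)C(C)(C)C)CCC[C@]2(C)[C@H]1CC/C(C)=C\C(=O)OC
F4 | step 5 | 6α,7α-diol enol acetate (acetoxymethylidene on C8, 18-OTBS, isopropyl ketone chain on C9β) | CC(=O)OC=C1[C@H](O)[C@H](O)[C@H]2[C@](C)(CO[Si](C)(C)C(C)(C)C)CCC[C@]2(C)[C@H]1CCC(=O)C(C)C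
F5 | step 5 | 6α,7α-dihydroxy aldehyde (formyl on C8, C8 epimers) | O=CC1[C@H](O)[C@H](O)[C@H]2[C@](C)(CO[Si](C)(C)C(C)(C)C)CCC[C@]2(C)[C@H]1CCC(=O)C(C)C
F6 | step 7 | 13,17-diol (C7=C8, hydroxymethyl on C8, 3-hydroxy-4-methylpentyl on C9β, C13 epimers) | OCC1=C[C@H](O[Si](C)(C)C(C)(C)C)[C@H]2[C@](C)(CO[Si](C)(C)C(C)(C)C)CCC[C@]2(C)[C@H]1CCC(O)C(C)C
F7 | step 7 | N-allyl-N-(2-nitrobenzenesulfonyl)hydrazine from F6 | NN(CC1=C[C@H](O[Si](C)(C)C(C)(C)C)[C@H]2[C@](C)(CO[Si](C)(C)C(C)(C)C)CCC[C@]2(C)[C@H]1CCC(O)C(C)C)S(=O)(=O)c1ccccc1[N+](=O)[O-]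
F8 | step 7 | 8(17)-methylene C13 alcohol (3-hydroxy-4-methylpentyl on C9β, C13 epimers) | C=C1C[C@H](O[Si](C)(C)C(C)(C)C)[C@H]2[C@](C)(CO[Si](C)(C)C(C)(C)C)CCC[C@]2(C)[C@H]1CCC(O)C(C)C
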